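Conventions: each flavone half is numbered as a flavone. Rings A (benzo), C (pyranone) and B (2-aryl) belong to the 7-methoxyflavone half; rings D (benzo), F (pyranone) and E (the para-phenylene of the ether) belong to the 5,7-dihydroxyflavone half.

## Analysis of the target

Isocryptomerin 21 is a biflavone without any stereocentre: a 5-hydroxy-7-methoxyflavone (rings A, C, B, with a para hydroxyl on ring B) is joined through an ether oxygen on C6 of ring A to the para carbon of ring E, the 2-aryl ring of a 5,7-dihydroxyflavone (rings F, D). Every ring carbon is sp2, so the problems are regiochemistry and chemoselectivity only. The sensitive groups are four phenols of different acidity (both 5-hydroxyls are chelated to a C4 carbonyl), one methyl ether on O7 of ring A that must survive whatever frees the phenols, and two 4-pyranone rings that open under hot alkali or hard nucleophiles. The hard part is the diaryl ether: its oxygen sits on C6 between the oxygenated carbons C5 and C7, so an aryl–oxygen coupling there would have to work at a doubly ortho-substituted, very electron-rich carbon. In addition, any route that closes ring C onto a phloroglucinol-type ring A must tell C6 from C8 and the C5 oxygen from the C7 oxygen. The feature used here is that C5, C6 and C7 of ring A, with their three oxygens, are the three carbons of a 2-aryloxymalonyl unit, C6 being the central carbon that already carries the ether oxygen. The other three carbons of ring A, C8, C8a and C4a, correspond to the methyl carbon, C6 and C5 of a 2-aryl-6-methyl-4-pyranone in which rings C and B are complete. Ring A can therefore be formed last from two three-carbon pieces, and the ether oxygen is attached to its carbon by a simple alkylation before ring A exists.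

## Retrosynthetic reasoning

**21 to 20.** The last disconnection removes three O–benzyl bonds, on the para oxygen of ring B and on O5 and O7 of ring D. Benzyl is chosen for all three because it tolerates strong amide base, acid, alkylation and palladium catalysis, and because a boron Lewis acid with a cation trap cleaves benzyl aryl ethers while sparing a methyl ether. The forward step has to free three phenols without touching the O7 methyl group of ring A, the diaryl ether or the pyranones.

**20 to 14 and 18.** The bond between C2 of ring F and ring E is cut. This cut separates the demanding half (rings A, C, B with ring E attached through the ether) from the simple chromone 18, which holds rings F and D with their oxygens in place. Cutting inside ring F instead would require diketone chemistry on the large fragment. The forward reaction is a palladium-catalysed conjugate arylation of 18 by boronic acid 14, passing through flavanone 19, which is dehydrogenated in the same flask.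

**14 to 12.** The C–B bond is traced back through pinacol boronate 13 to the C–Br bond of 12. The bromine is carried from the start as a para substituent of ring E that is inert to all earlier conditions.

**18 to 16 to 15.** C2 of 18 is a single carbon added to the acetyl group of 16 by way of enaminone 17, and the O1–C2 bond closes on the free hydroxyl of 16. Acetophenone 16 is the dibenzyl ether of commercial 15; the hydroxyl that stays free is the one held by the acetyl carbonyl.

**12 to 11.** The O7–CH3 bond is cut. With the ring B oxygen benzylated, 11 has only two hydroxyls, and they differ sharply: O5–H is chelated to the C4 carbonyl, O7–H is not. The methyl group is put on after ring A is formed because the ring-forming step delivers both oxygens as free hydroxyls, and the chromone carbonyl then distinguishes them.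

**11 to 4 and 9 (key disconnection).** The bonds C7–C8 and C4a–C5 are cut. These are the two bonds that join the malonyl three-carbon unit to the pyranone three-carbon unit. Cutting them removes ring A and leaves the ether oxygen on the sp3 central carbon of malonate 9, where it can be installed by substitution. This avoids an aryl–oxygen coupling at a crowded carbon and removes the C6/C8 ambiguity. Rings C and B arrive ready-made in 4. In the forward direction 4 must act as a carbon-only 1,3-dinucleophile (methyl carbon first, then C5) towards 9 as a 1,3-dielectrophile, by way of keto ester 10.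

**4 to 3 to 1 and 2.** The pyranone O–C bond of 4 is opened to triketone 3. The bond between the aroyl carbon and the adjacent methylene of 3 is then cut, giving diketone 1 and ester 2. Forward, this is a terminal aroylation of 1 followed by cyclodehydration.

**9 to 8 to 7 to 5 and 6.** The two activated ester C–O bonds of 9 go back to diacid 8 and diester 7. The ether bond between the phenol oxygen of 5 and the central carbon of 6 is then cut. This is where the troublesome ether of the target is actually made, as an SN2 alkylation of a phenoxide.

## Alternatives that were turned down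

**Alternative 1:** The O1–C8a bond of ring F is cut. In the forward direction the 1,3-diketone A1, whose 2,4,6-trifluorobenzoyl group is the future ring D, would be treated with K2CO3 in DMF. The enolate oxygen displaces an ortho fluoride and closes ring F, giving the 5,7-difluoroflavone A2.
- For it: intramolecular SNAr on an ortho-fluoroaryl ketone is dependable. The two ortho fluorines are equivalent, so ring F can close in only one way. The closure is mild and basic, and ring D needs no phenol protection. On reliability of the key step this alternative is stronger than the chosen route.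
- Against it: the step makes one C–O bond in the half of the molecule that poses no problem. A1 already contains ring A with its aryloxy group on C6, so the hindered ether and the C6/C8 question must have been solved beforehand by other means. A2 still has fluorine where the target has hydroxyl, so two further SNAr exchanges are needed, the second on a ring deactivated by the first alkoxide, with nucleophiles that can also add to C2 of either pyranone. Deprotections follow, including cleavage of the O5 methyl group of ring A next to the O7 methyl group.
- Comparison: the chosen strategy gives up precedent for its key step. In return that step builds ring A with the ether in place, and ring D enters with its oxygens already present.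

**Alternative 2:** Two C–C bonds of ring E are cut, so that the para-phenylene arises from a 2-pyranone and an alkyne. The coumalate ester A3 and the aryl ynol ether A4 would be heated together; cycloaddition across C3 and C6 of A3 followed by decarboxylation gives the 4-aryloxybenzoate A5.
- For it: like the chosen route, it never couples an aryl group to the crowded oxygen, because ring E grows on a phenol oxygen of the ring A precursor. The reaction type is known for electron-rich alkynes, and the polarity (nucleophilic terminal alkyne carbon to C6 of A3) predicts the para isomer. In precedent this key step is the stronger one.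
- Against it: A4 needs several steps from a hindered phenol and is fragile towards water and heat. A5 contains neither pyranone ring, so ring A must still be acylated between two oxygens and both flavone halves built by two separate diketone and cyclodehydration sequences. The three oxygens of ring A in A5 must also be told apart later.
- Comparison: the chosen route reaches the same ether by an SN2 alkylation and has rings C and B in place when ring A forms, so far fewer steps follow the key step.

**Alternative 3:** The C4a–C5 bond of ring D is cut in a biomimetic sense. The 4-hydroxy-2-pyranone A6, a masked polyketide, would be opened by Mg(OMe)2, and the chain carbanion would attack the new ester in a Claisen cyclisation to give the acylphloroglucinol A7; acid would then close ring F.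
- For it: ring D is delivered with free hydroxyls, the symmetric phloroglucinol makes closure of ring F unambiguous, and magnesium-templated Claisen cyclisation of such chains has precedent. On protecting-group economy in ring D it is better than the chosen route, which needs two benzyl ethers there.
- Against it: ring D is a phloroglucinol that can be bought in the form of 15, so building it from a long poly-β-carbonyl chain spends many steps on the cheapest ring. The chain of A6 has several acidic sites and can close in the aldol mode as well as the Claisen mode. As in alternative 1, the ring A ether must already exist in A6.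
- Comparison: the chosen route spends its single risky step on ring A, the part of the molecule that cannot be bought.

Key step: step 6

Remark on the chemistry: 3 is written as the triketo tautomer although it should exist largely as enols. Compounds 10 and 19 are racemic, and each of these stereocentres disappears in the step in which it forms.

## Route

Step 1
Reactants: 1 acetylacetone (pentane-2,4-dione); 2 methyl 4-(benzyloxy)benzoate
Product: 3 1-[4-(benzyloxy)phenyl]hexane-1,3,5-trione
Conditions: 1 (1.5 equiv), NaH (5 equiv), DME, reflux; 2 (1.0 equiv) added slowly; cold aq. HCl work-up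
Reagents that add atoms: none
Why: Claisen-type aroylation of a β-diketone at its terminal methyl group: with excess NaH the diketone reacts through its dianion, the ester cannot enolise, and the triketone is held as a polyanion until acidification; the excess of 1 should suppress aroylation at both methyl groups.

Step 2
Reactants: 3 1-[4-(benzyloxy)phenyl]hexane-1,3,5-trione
Product: 4 2-[4-(benzyloxy)phenyl]-6-methyl-4H-pyran-4-one
Conditions: TFA/CH2Cl2 (1:1), 0 °C → rt
Reagents that add atoms: none
Why: Acid-catalysed cyclodehydration of a 1,3,5-triketone: an enol oxygen adds to the protonated terminal carbonyl and loss of water gives the aromatic 4-pyranone. TFA is preferred to cold concentrated H2SO4 because the benzyl aryl ether, deactivated by the para acyl group, should survive it.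

Step 3
Reactants: 5 4-bromophenol; 6 diethyl bromomalonate
Product: 7 diethyl 2-(4-bromophenoxy)malonate
Conditions: K2CO3, acetone, reflux
Reagents that add atoms: none
Why: Williamson ether synthesis: the phenoxide displaces bromide from the doubly activated secondary carbon (SN2), the same O-alkylation that opens benzofuran syntheses from salicylaldehydes; the weak base leaves the esters intact.

Step 4
Reactants: 7 diethyl 2-(4-bromophenoxy)malonate
Product: 8 2-(4-bromophenoxy)malonic acid
Conditions: NaOH (2.5 equiv), EtOH/H2O, 0 °C → rt; then aq. HCl, 0 °C
Reagents that add atoms: sodium hydroxide, [Na+].[OH-]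
Why: Saponification of both ethyl esters; it is run at or below room temperature and acidified cold because 2-aryloxymalonic acids decarboxylate on heating.

Step 5
Reactants: 8 2-(4-bromophenoxy)malonic acid
Product: 9 bis(2,4,6-trichlorophenyl) 2-(4-bromophenoxy)malonate
Conditions: 2,4,6-trichlorophenol (2.0 equiv), POCl3, 90 °C
Reagents that add atoms: 2,4,6-trichlorophenol, Oc1c(Cl)cc(Cl)cc1Cl
Why: Standard preparation of active malonates: POCl3 activates the carboxyl groups as acid chloride or mixed anhydride, which then acylate the poorly nucleophilic phenol; HCl escapes and the diester should crystallise.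

Step 6
Reactants: 4 2-[4-(benzyloxy)phenyl]-6-methyl-4H-pyran-4-one; 9 bis(2,4,6-trichlorophenyl) 2-(4-bromophenoxy)malonate
Product: 11 2-[4-(benzyloxy)phenyl]-6-(4-bromophenoxy)-5,7-dihydroxy-4H-chromen-4-one, via keto ester 10 (not isolated)
Conditions: LiN(SiMe3)2 (4.2 equiv, in two portions), 9 (1.1 equiv), THF, −78 °C → 50 °C; aq. HCl work-up
Reagents that add atoms: none
Why: Proposed new method: LiN(SiMe3)2 deprotonates the 6-methyl group of 4 to a vinylogous enolate, and its exocyclic carbon is acylated by 9 (directly, or after 9 has lost an aryloxide by E1cB to give an aryloxy-substituted acylketene), which forms C7–C8 and gives keto ester 10 as its enolate. Further base removes a proton from the new CH2 group, and the resulting anion is conjugated through the pyranone to its C5; this carbon attacks the remaining active ester carbonyl in a 6-exo-trig acyl substitution (or, if 10 first collapses to its acylketene, closes by 6π-electrocyclisation of the dienylketene), forming C4a–C5 and ring A. Loss of the second aryloxide and two enolisations make ring A aromatic, so the product leaves as its dianion and four equivalents of base are consumed. The closest known reaction types are the cyclocondensation of bis(2,4,6-trichlorophenyl) malonates with 1,3-dinucleophiles, the C-acylation of laterally lithiated 2-methyl-4-pyranones and dienylketene benzannulation. No stereocentre is created, and the one in 10 is lost on aromatisation. The step needs closure through carbon and the ether oxygen on C6: the methyl carbon, C6 and C5 of 4 form a carbon-only 1,3-dinucleophile, an oxygen nucleophile in 10 could only close a strained four-membered lactone, and because the aryloxy group sits on the middle carbon of the malonyl unit it must end up on C6 between the two new hydroxyls, so an 8-aryloxy isomer has no pathway.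

Step 7
Reactants: 11 2-[4-(benzyloxy)phenyl]-6-(4-bromophenoxy)-5,7-dihydroxy-4H-chromen-4-one
Product: 12 2-[4-(benzyloxy)phenyl]-6-(4-bromophenoxy)-5-hydroxy-7-methoxy-4H-chromen-4-one
Conditions: MeI (1.1 equiv), K2CO3 (1.2 equiv), acetone, rt → 40 °C
Reagents that add atoms: iodomethane, CI
Why: Williamson methylation: the 7-hydroxyl is the more acidic and is free, whereas the 5-hydroxyl is locked in a hydrogen bond to the C4 carbonyl, so one equivalent of base and MeI should methylate O7 only.

Step 8
Reactants: 12 2-[4-(benzyloxy)phenyl]-6-(4-bromophenoxy)-5-hydroxy-7-methoxy-4H-chromen-4-one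
Product: 14 [4-({2-[4-(benzyloxy)phenyl]-5-hydroxy-7-methoxy-4-oxo-4H-chromen-6-yl}oxy)phenyl]boronic acid, via pinacol boronate 13 (not isolated)
Conditions: B2pin2, Pd(dppf)Cl2 (5 mol %), KOAc, 1,4-dioxane, 90 °C; then MeB(OH)2 (excess), 0.1 M HCl/acetone, rt
Reagents that add atoms: bis(pinacolato)diboron, CC1(C)OB(OC1(C)C)B1OC(C)(C)C(C)(C)O1; water, O
Why: Miyaura borylation: oxidative addition of the aryl bromide to zerovalent palladium, acetate-assisted transmetalation with B2pin2 and reductive elimination give 13, and KOAc is too weak to harm the pyranone or the chelated phenol. Transesterification to the volatile pinacol ester of MeB(OH)2 then frees the boronic acid that the next step needs for transmetalation.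

Step 9
Reactants: 15 1-(2,4,6-trihydroxyphenyl)ethan-1-one
Product: 16 1-[2,4-bis(benzyloxy)-6-hydroxyphenyl]ethan-1-one
Conditions: BnBr (2.1 equiv), K2CO3, acetone, reflux
Reagents that add atoms: benzyl bromide, BrCc1ccccc1
Why: Williamson benzylation of the para hydroxyl and one ortho hydroxyl; the remaining ortho hydroxyl is held in a hydrogen bond to the acetyl carbonyl and should stay free when the halide is limited to two equivalents.

Step 10
Reactants: 16 1-[2,4-bis(benzyloxy)-6-hydroxyphenyl]ethan-1-one
Product: 18 5,7-bis(benzyloxy)-4H-chromen-4-one, via enaminone 17 (not isolated)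
Conditions: Me2NCH(OMe)2, toluene, 100 °C; then conc. HCl (cat.), CH2Cl2, 40 °C
Reagents that add atoms: N,N-dimethylformamide dimethyl acetal, COC(OC)N(C)C
Why: Enaminone route to 2,3-unsubstituted chromones: the amide acetal condenses with the acetyl methyl group to give 17, and acid triggers conjugate addition of the phenol and loss of dimethylamine, which closes the pyranone.

Step 11
Reactants: 14 [4-({2-[4-(benzyloxy)phenyl]-5-hydroxy-7-methoxy-4-oxo-4H-chromen-6-yl}oxy)phenyl]boronic acid; 18 5,7-bis(benzyloxy)-4H-chromen-4-one
Product: 20 6-{4-[5,7-bis(benzyloxy)-4-oxo-4H-chromen-2-yl]phenoxy}-2-[4-(benzyloxy)phenyl]-5-hydroxy-7-methoxy-4H-chromen-4-one, via flavanone 19 (not isolated)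
Conditions: Pd(OAc)2 (10 mol %), 2,2'-bipyridine (20 mol %), 18 (2.5 equiv), AcOH/THF/H2O, 60 °C; then DDQ, 1,4-dioxane, 90 °C
Reagents that add atoms: none
Why: Conjugate addition of an arylboronic acid to a chromone catalysed by divalent palladium: transmetalation gives an aryl–palladium species that inserts the C2=C3 bond with the aryl group going to C2, and protonolysis of the palladium enolate gives flavanone 19, which DDQ dehydrogenates to the flavone. The acidic medium keeps the chelated phenol protonated, and the chromone is used in excess because 14 is the valuable partner.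

Step 12
Reactants: 20 6-{4-[5,7-bis(benzyloxy)-4-oxo-4H-chromen-2-yl]phenoxy}-2-[4-(benzyloxy)phenyl]-5-hydroxy-7-methoxy-4H-chromen-4-one
Product: 21 isocryptomerin, 6-[4-(5,7-dihydroxy-4-oxo-4H-chromen-2-yl)phenoxy]-5-hydroxy-2-(4-hydroxyphenyl)-7-methoxy-4H-chromen-4-one
Conditions: BCl3 (excess), C6HMe5, CH2Cl2, −78 → −20 °C; MeOH quench
Reagents that add atoms: none
Why: Lewis-acid debenzylation: BCl3 coordinates the benzyl ether oxygens and the benzyl cations are captured by pentamethylbenzene (Friedel–Crafts), which prevents C-benzylation of ring D. At low temperature the O7 methyl ether, which is neither benzylic nor chelated to a carbonyl, and the diaryl ether should remain.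

## Compound list

1 | acetylacetone (pentane-2,4-dione) | CC(=O)CC(C)=O | starting material
2 | methyl 4-(benzyloxy)benzoate | COC(=O)c1ccc(OCc2ccccc2)cc1 | starting material
3 | 1-[4-(benzyloxy)phenyl]hexane-1,3,5-trione | CC(=O)CC(=O)CC(=O)c1ccc(OCc2ccccc2)cc1 | intermediate
4 | 2-[4-(benzyloxy)phenyl]-6-methyl-4H-pyran-4-one | Cc1cc(=O)cc(-c2ccc(OCc3ccccc3)cc2)o1 | intermediate
5 | 4-bromophenol | Oc1ccc(Br)cc1 | starting material
6 | diethyl bromomalonate | CCOC(=O)C(Br)C(=O)OCC | starting material
7 | diethyl 2-(4-bromophenoxy)malonate | CCOC(=O)C(Oc1ccc(Br)cc1)C(=O)OCC | intermediate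
8 | 2-(4-bromophenoxy)malonic acid | OC(=O)C(Oc1ccc(Br)cc1)C(=O)O | intermediate
9 | bis(2,4,6-trichlorophenyl) 2-(4-bromophenoxy)malonate | O=C(Oc1c(Cl)cc(Cl)cc1Cl)C(Oc1ccc(Br)cc1)C(=O)Oc1c(Cl)cc(Cl)cc1Cl | intermediate
10 | 2,4,6-trichlorophenyl 4-{6-[4-(benzyloxy)phenyl]-4-oxo-4H-pyran-2-yl}-2-(4-bromophenoxy)-3-oxobutanoate (racemic) | O=C(Oc1c(Cl)cc(Cl)cc1Cl)C(Oc1ccc(Br)cc1)C(=O)Cc1cc(=O)cc(-c2ccc(OCc3ccccc3)cc2)o1 | intermediate (not isolated)
11 | 2-[4-(benzyloxy)phenyl]-6-(4-bromophenoxy)-5,7-dihydroxy-4H-chromen-4-one | O=c1cc(-c2ccc(OCc3ccccc3)cc2)oc2cc(O)c(Oc3ccc(Br)cc3)c(O)c12 | intermediate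
12 | 2-[4-(benzyloxy)phenyl]-6-(4-bromophenoxy)-5-hydroxy-7-methoxy-4H-chromen-4-one | COc1cc2oc(-c3ccc(OCc4ccccc4)cc3)cc(=O)c2c(O)c1Oc1ccc(Br)cc1 | intermediate
13 | 2-[4-(benzyloxy)phenyl]-5-hydroxy-7-methoxy-6-[4-(4,4,5,5-tetramethyl-1,3,2-dioxaborolan-2-yl)phenoxy]-4H-chromen-4-one | COc1cc2oc(-c3ccc(OCc4ccccc4)cc3)cc(=O)c2c(O)c1Oc1ccc(B2OC(C)(C)C(C)(C)O2)cc1 | intermediate (not isolated)
14 | [4-({2-[4-(benzyloxy)phenyl]-5-hydroxy-7-methoxy-4-oxo-4H-chromen-6-yl}oxy)phenyl]boronic acid | COc1cc2oc(-c3ccc(OCc4ccccc4)cc3)cc(=O)c2c(O)c1Oc1ccc(B(O)O)cc1 | intermediate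
15 | 1-(2,4,6-trihydroxyphenyl)ethan-1-one | CC(=O)c1c(O)cc(O)cc1O | starting material
16 | 1-[2,4-bis(benzyloxy)-6-hydroxyphenyl]ethan-1-one | CC(=O)c1c(O)cc(OCc2ccccc2)cc1OCc1ccccc1 | intermediate
17 | (E)-1-[2,4-bis(benzyloxy)-6-hydroxyphenyl]-3-(dimethylamino)prop-2-en-1-one | CN(C)/C=C/C(=O)c1c(O)cc(OCc2ccccc2)cc1OCc1ccccc1 | intermediate (not isolated)
18 | 5,7-bis(benzyloxy)-4H-chromen-4-one | O=c1ccoc2cc(OCc3ccccc3)cc(OCc3ccccc3)c12 | intermediate
19 | 6-{4-[5,7-bis(benzyloxy)-4-oxochroman-2-yl]phenoxy}-2-[4-(benzyloxy)phenyl]-5-hydroxy-7-methoxy-4H-chromen-4-one (racemic) | COc1cc2oc(-c3ccc(OCc4ccccc4)cc3)cc(=O)c2c(O)c1Oc1ccc(C2CC(=O)c3c(OCc4ccccc4)cc(OCc4ccccc4)cc3O2)cc1 | intermediate (not isolated)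
20 | 6-{4-[5,7-bis(benzyloxy)-4-oxo-4H-chromen-2-yl]phenoxy}-2-[4-(benzyloxy)phenyl]-5-hydroxy-7-methoxy-4H-chromen-4-one | COc1cc2oc(-c3ccc(OCc4ccccc4)cc3)cc(=O)c2c(O)c1Oc1ccc(-c2cc(=O)c3c(OCc4ccccc4)cc(OCc4ccccc4)cc3o2)cc1 | intermediate
21 | isocryptomerin | COc1cc2oc(-c3ccc(O)cc3)cc(=O)c2c(O)c1Oc1ccc(-c2cc(=O)c3c(O)cc(O)cc3o2)cc1 | target

## Step count and risk

Total step count: 12. Longest linear sequence: 8 steps (steps 3, 4, 5, 6, 7, 8, 11 and 12, from 4-bromophenol 5).

**Step 6 (key step; the one step that carries the label for a new method).**
- What may go wrong: acylation at the carbonyl oxygen of the pyranone dienolate instead of the methyl carbon; consumption of the ketene released from 9 by the amide base or by oligomerisation before the carbanion traps it; or stalling at the stage of 10 because C5 of the pyranone is only a weak nucleophile, so that hydrolysis and decarboxylation take over on work-up.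
- Precautions inside the step: the anion of 4 is formed with one equivalent of base, combined cold with the enolate of 9, and the remaining base is added only after the first acylation.
- Fallback (known chemistry): it sets out from ester 2, with syringaldehyde as a new commercial material, and comes back to the route at 12, replacing steps 1 to 7.
  - Syringaldehyde is O-arylated with bis(4-bromophenyl)iodonium triflate (KOtBu, THF) to 4-(4-bromophenoxy)-3,5-dimethoxybenzaldehyde F1.
  - Baeyer–Villiger oxidation with mCPBA gives 4-(4-bromophenoxy)-3,5-dimethoxyphenyl formate F2, and methanolysis (K2CO3, MeOH) gives 4-(4-bromophenoxy)-3,5-dimethoxyphenol F3.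
  - Friedel–Crafts acetylation ortho to the hydroxyl (Ac2O, BF3·OEt2) gives 1-[3-(4-bromophenoxy)-6-hydroxy-2,4-dimethoxyphenyl]ethan-1-one F4.
  - Claisen condensation of its dianion (LiN(SiMe3)2, THF) with ester 2 gives 1-[4-(benzyloxy)phenyl]-3-[3-(4-bromophenoxy)-6-hydroxy-2,4-dimethoxyphenyl]propane-1,3-dione F5.
  - Cyclodehydration (AcOH, catalytic H2SO4) gives 2-[4-(benzyloxy)phenyl]-6-(4-bromophenoxy)-5,7-dimethoxy-4H-chromen-4-one F6, and MgBr2·OEt2 removes the chelated methyl group on O5 to give 12.
  - The free hydroxyl of F3 fixes which oxygen becomes O1, so the aryloxy group must end on C6.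

**Step 11.**
- What may go wrong: protodeboronation or oxidative homocoupling of 14, which is the limiting partner; binding of palladium by the 5-hydroxy-4-keto chelate of ring A; or incomplete dehydrogenation of 19.
- Fallback: it sets out from bromide 12 and acetophenone 16 and comes back at 20, which also makes steps 8 and 10 unnecessary.
  - Palladium-catalysed methoxycarbonylation of 12 (Pd(OAc)2, Xantphos, CO, Et3N, MeOH/toluene) gives methyl 4-({2-[4-(benzyloxy)phenyl]-5-hydroxy-7-methoxy-4-oxo-4H-chromen-6-yl}oxy)benzoate F7.
  - Claisen condensation with the dianion of 16 (LiN(SiMe3)2, THF, with one further equivalent for the phenol of F7) gives 1-[2,4-bis(benzyloxy)-6-hydroxyphenyl]-3-[4-({2-[4-(benzyloxy)phenyl]-5-hydroxy-7-methoxy-4-oxo-4H-chromen-6-yl}oxy)phenyl]propane-1,3-dione F8.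
  - Acid cyclodehydration (AcOH, catalytic H2SO4) closes ring F and gives 20.

**Step 5.**
- What may go wrong: decarboxylation of the aryloxymalonic acid in hot POCl3 before both carboxyl groups are esterified, or esterification stopping at the half ester.
- Fallback: it sets out from 8 and comes back at 9. (COCl)2 with catalytic DMF in CH2Cl2 at 0 °C converts 8 into 2-(4-bromophenoxy)malonyl dichloride F9, which is esterified with 2,4,6-trichlorophenol at 0 °C without any heating.

**Step 12.**
- What may go wrong: partial loss of the O7 methyl group if the mixture warms, incomplete cleavage of the least activated benzyl ether, or C-benzylation of ring D if cation capture is too slow.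
- Fallback: it sets out from 20 and comes back at 21. Catalytic hydrogenolysis (H2, 1 atm, Pd/C, THF/MeOH, rt) cannot cleave a methyl ether; it is stopped at the calculated uptake to spare the C2=C3 bonds. No new compound is formed.

## Further compounds

F1 | step 6 | 4-(4-bromophenoxy)-3,5-dimethoxybenzaldehyde | COc1cc(C=O)cc(OC)c1Oc1ccc(Br)cc1
F2 | step 6 | 4-(4-bromophenoxy)-3,5-dimethoxyphenyl formate | COc1cc(OC=O)cc(OC)c1Oc1ccc(Br)cc1
F3 | step 6 | 4-(4-bromophenoxy)-3,5-dimethoxyphenol | COc1cc(O)cc(OC)c1Oc1ccc(Br)cc1
F4 | step 6 | 1-[3-(4-bromophenoxy)-6-hydroxy-2,4-dimethoxyphenyl]ethan-1-one | CC(=O)c1c(O)cc(OC)c(Oc2ccc(Br)cc2)c1OC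
F5 | step 6 | 1-[4-(benzyloxy)phenyl]-3-[3-(4-bromophenoxy)-6-hydroxy-2,4-dimethoxyphenyl]propane-1,3-dione | O=C(CC(=O)c1ccc(OCc2ccccc2)cc1)c1c(O)cc(OC)c(Oc2ccc(Br)cc2)c1OC
F6 | step 6 | 2-[4-(benzyloxy)phenyl]-6-(4-bromophenoxy)-5,7-dimethoxy-4H-chromen-4-one | COc1cc2oc(-c3ccc(OCc4ccccc4)cc3)cc(=O)c2c(OC)c1Oc1ccc(Br)cc1
F7 | step 11 | methyl 4-({2-[4-(benzyloxy)phenyl]-5-hydroxy-7-methoxy-4-oxo-4H-chromen-6-yl}oxy)benzoate | COC(=O)c1ccc(Oc2c(OC)cc3oc(-c4ccc(OCc5ccccc5)cc4)cc(=O)c3c2O)cc1
F8 | step 11 | 1-[2,4-bis(benzyloxy)-6-hydroxyphenyl]-3-[4-({2-[4-(benzyloxy)phenyl]-5-hydroxy-7-methoxy-4-oxo-4H-chromen-6-yl}oxy)phenyl]propane-1,3-dione | COc1cc2oc(-c3ccc(OCc4ccccc4)cc3)cc(=O)c2c(O)c1Oc1ccc(C(=O)CC(=O)c2c(O)cc(OCc3ccccc3)cc2OCc2ccccc2)cc1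
F9 | step 5 | 2-(4-bromophenoxy)malonyl dichloride | O=C(Cl)C(Oc1ccc(Br)cc1)C(=O)Cl
F0 | step 12 | none | none
A1 | alternative 1 | 1-[4-({2-[4-(benzyloxy)phenyl]-5,7-dimethoxy-4-oxo-4H-chromen-6-yl}oxy)phenyl]-3-(2,4,6-trifluorophenyl)propane-1,3-dione | COc1cc2oc(-c3ccc(OCc4ccccc4)cc3)cc(=O)c2c(OC)c1Oc1ccc(C(=O)CC(=O)c2c(F)cc(F)cc2F)cc1
A2 | alternative 1 | 2-[4-(benzyloxy)phenyl]-6-[4-(5,7-difluoro-4-oxo-4H-chromen-2-yl)phenoxy]-5,7-dimethoxy-4H-chromen-4-one | COc1cc2oc(-c3ccc(OCc4ccccc4)cc3)cc(=O)c2c(OC)c1Oc1ccc(-c2cc(=O)c3c(F)cc(F)cc3o2)cc1
A3 | alternative 2 | methyl coumalate (methyl 2-oxo-2H-pyran-5-carboxylate) | COC(=O)c1ccc(=O)oc1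
A4 | alternative 2 | 5-(benzyloxy)-2-(ethynyloxy)-1,3-dimethoxybenzene | C#COc1c(OC)cc(OCc2ccccc2)cc1OC
A5 | alternative 2 | methyl 4-[4-(benzyloxy)-2,6-dimethoxyphenoxy]benzoate | COC(=O)c1ccc(Oc2c(OC)cc(OCc3ccccc3)cc2OC)cc1
A6 | alternative 3 | 6-{4-[4-({2-[4-(benzyloxy)phenyl]-5,7-dimethoxy-4-oxo-4H-chromen-6-yl}oxy)phenyl]-2,4-dioxobutyl}-4-hydroxy-2H-pyran-2-one | COc1cc2oc(-c3ccc(OCc4ccccc4)cc3)cc(=O)c2c(OC)c1Oc1ccc(C(=O)CC(=O)Cc2cc(O)cc(=O)o2)cc1
A7 | alternative 3 | 1-[4-({2-[4-(benzyloxy)phenyl]-5,7-dimethoxy-4-oxo-4H-chromen-6-yl}oxy)phenyl]-3-(2,4,6-trihydroxyphenyl)propane-1,3-dione | COc1cc2oc(-c3ccc(OCc4ccccc4)cc3)cc(=O)c2c(OC)c1Oc1ccc(C(=O)CC(=O)c2c(O)cc(O)cc2O)cc1
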